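(The runs are calculated for an exercise; the scatter is artificial.)

The slowness of the theta run sits at its start, and that slowness is worth measuring before anything else.

| setting | theta | alpha | beta | epsilon | delta |
|---|---|---|---|---|---|
| Q | 50.0 mM | 30.0 mM | 75.0 mM | 50.0 mM | 17.0 mM |
| L | 75.0 mM | 55.0 mM | 75.0 mM | 75.0 mM | 75.0 mM |
| Z | 4.00 mM | 4.00 mM | 4.00 mM | 8.00 mM | 1.30 mM |
| time |  |  |  |  | 9.8 min |

- theta run (time / min: [Q] / mM): 1.6: 45.57; 3.3: 39.99; 4.9: 35.11; 6.5: 30.94; 8.2: 26.83; 9.8: 23.24
- alpha run (time / min: [Q] / mM): 1.6: 27.12; 3.3: 23.72; 4.9: 20.62; 6.5: 17.70; 8.2: 15.49; 9.8: 13.32
- beta run (time / min: [Q] / mM): 1.6: 68.98; 3.3: 61.55; 4.9: 54.21; 6.5: 48.33; 8.2: 42.53; 9.8: 37.73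
- epsilon run (time / min: [Q] / mM): 1.6: 34.03; 3.3: 19.01; 4.9: 11.10; 6.5: 5.83; 8.2: 3.58; 9.8: 1.68

(standard deviation of a reading: 0.2 mM)

- Overall: Q + L -> G, with Z as catalyst.
- Constant volume, constant temperature.
- What is held in complexes is read along with the free species.
- "The second partner" is L.
- An order is taken over about fifteen percent of the charge, up and down.

1. how the opening rate goes with [Q] round the charge of the theta run: the exponent of the rate at two percent of Q gone to G (one fixed amount of G, the same in the runs compared)
2. how the opening rate goes with [Z] round the charge of the theta run: the exponent of the rate at two percent of Q gone to G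
3. the alpha run starts with 20.0 mM less of Q and of L than the theta run, and with no G. Compared where both hold the same amount of Q, once fifteen percent of what the alpha run was charged with has turned into G, is the alpha run faster, slower or alike (within a tenth)?
4. Q in the delta run at 9.8 min, as a share of the Q charged
5. which of these the readings show (the second partner kills the catalyst / the two partners rest in a complex / the second partner is lost in pairs / the catalyst wakes slowly)

Read each table as ln[Q] against time. From its second reading to its last, the theta run falls on a nearly straight line with a late constant of 0.0835 min⁻¹. Over its first 1.6 min, though, it manages 0.0580 min⁻¹, which is slower than the late constant. In the theta run the delay comes to 0.625 min: this is the lost time (the induction period), the time of the second reading less the time the late constant needs to bring [Q] from the charge to that reading. The scatter of that one reading shifts it by 0.0599 min.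

Now take the other tables in turn. The alpha run has a late constant of 0.0888 min⁻¹ and a lost time of 0.654 min. Its constant is 1.06 of the theta value, so at equal [Q] you should expect the alpha and theta runs to go alike.

The beta run, with more Q, has a constant of 0.0753 min⁻¹, lower than that of the theta run, and its lost time is 0.675 min.

The epsilon run, read up to 6.5 min, has twice the Z of the theta run. Its constant of 0.369 min⁻¹ is 4.42 times the theta constant, so the late pace goes as [Z] to the power 2.15. Yet its lost time, 0.682 min, stays about that of the theta run.

So the pace moves with the charge while the lost time does not, and a delay of that kind reads as a catalyst that wakes slowly.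

This also bears on the opening orders. At its late constant the theta run turns two percent of its Q in 0.240 min, and the epsilon run in 0.0542 min. Both times lie inside the lost time, so the opening rates are taken on a catalyst still waking, and their orders should stand below the late ones.

My own reckoning for the delta run takes the alpha constant, the nearest in [Q], and scales it by [Z] squared to 0.009377 min⁻¹. Over 9.8 min less the lost time, that leaves 91.8% of the charge.

The forecast gave 0.55 for [Q], 1.35 for [Z], alike, 90% for the delta run, which is lower than my figure, and the catalyst wakes slowly. Its ground for the orders was: “Faster runs reach that point earlier, so the apparent orders shrink”.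

Behind the readings stand these steps, with Z the sleeping form and Gu the awake one:

    Gu + Q ⇌ ZQ, settled at all times (6.840 M⁻¹)
    Gu + L ⇌ ZL, settled at all times (24.00 M⁻¹)
    ZQ + ZL → G + 2 Gu (3732 M⁻¹ min⁻¹)
    Z + L → Gu + L (56.64 M⁻¹ min⁻¹)

The delta run holds 91.7% of its charge at 9.8 min. The other answers are 0.60 for [Q], 1.5 for [Z], alike, and the catalyst wakes slowly. The pace at which Z wakes makes no difference to that delta share. Carried to the epsilon run, the lost time of the theta run, 0.625 min, plus the natural log of two over the epsilon constant comes to 2.50 min, and the G made in the epsilon run reached half of the Q charged at 2.53 min.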